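**Plan**

- Retrosynthesis: the four silyl groups come off last; the O4–C(glyceryl) ether of ring A is cut back to a ring A phenol and diethyl bromomalonate; the C8–O4' aryl ether and the C7–OH bond are then cut together, giving sinapyl alcohol and dihydrosinapyl alcohol.
- Enabling feature: C7 (carbinol) and C8 (ether to O4' of ring B) are adjacent and para to O4 of ring A, an arylglycerol 8-O-4' aryl ether. O4' of ring B lies between the methoxy-bearing C3' and C5' and opposite the alkyl-bearing C1', so a ring B phenoxy radical can bond productively only through oxygen.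
- Forward order: sinapic acid gives sinapyl alcohol, and 4-allyl-2,6-dimethoxyphenol gives dihydrosinapyl alcohol. Ag2O cross-coupling followed by hydration joins the two C9 units (no ring is formed). O4 is then alkylated with the malonate, the esters are reduced and the primary hydroxyls are silylated.
- Stereochemistry: the coupling gives all four stereoisomers. Oxidation to the C7 ketone erases C7. A ruthenium-catalysed asymmetric transfer hydrogenation with dynamic kinetic resolution then sets C7 (R, catalyst control) and C8 (R, by enolisation and Felkin–Anh matching).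

Key step: step 4

Remark on the chemistry: centres that are not yet fixed (C7, C8) are written without descriptors, and such compounds are mixtures of all stereoisomers at those centres. C7–C9 are the side-chain carbons on ring A and primed atoms belong to ring B. The phenol of 4 is assumed to be O-borylated by 9-BBN in step 3.

**Route**

Step 1
Reactants: 1 sinapic acid
Product: 2 methyl sinapate
Conditions: MeOH, H2SO4 (cat.), reflux
Reagents that add atoms: methanol, CO
Why: Fischer esterification in excess methanol under acid catalysis; the phenol and the E-alkene are inert and no stereocenter is formed.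

Step 2
Reactants: 2 methyl sinapate
Product: 3 sinapyl alcohol
Conditions: i-Bu2AlH (4.5 equiv), toluene, 0 °C; aq. potassium sodium tartrate (KNaC4H4O6) work-up
Reagents that add atoms: none
Why: Hydride 1,2-reduction of the conjugated ester by i-Bu2AlH (the first equivalent is spent on the phenol) should stop at the allylic alcohol and leave the E double bond untouched; no stereocenter is formed.

Step 3
Reactants: 4 4-allyl-2,6-dimethoxyphenol
Product: 6 dihydrosinapyl alcohol, via bis-9-BBN adduct 5 (not isolated)
Conditions: 9-BBN-H dimer (2.3 equiv B–H), THF, 0 °C to rt; then aq. NaOH, H2O2, 0 °C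
Reagents that add atoms: hydrogen peroxide, OO
Why: Hydroboration–oxidation: after the phenol O–H has consumed one B–H, the bulky borane adds boron to the terminal carbon of the allyl group (anti-Markovnikov) and alkaline peroxide replaces boron by hydroxyl, with no stereocenter created.

Step 4
Reactants: 3 sinapyl alcohol; 6 dihydrosinapyl alcohol
Product: 8 syringylglycerol 8-O-4' dihydrosinapyl ether (all four stereoisomers), via quinone methide 7 (not isolated)
Conditions: 6 (4 equiv, excess recovered), CH2Cl2–acetone, rt, dark; 3 (syringe pump) and Ag2O (2.5 equiv, in portions) added in parallel over 6 h; filter through Celite; then THF–H2O (1:1), HCl to pH 3, rt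
Reagents that add atoms: water, O
Why: Ag2O (monovalent silver, reduced to silver metal) takes one electron and one proton from each phenol; the sinapyl radical (spin on O4, C1, C3, C5, C8) and the ring B phenoxy radical (spin on O4', C1', C3', C5') combine C8 with O4' to give quinone methide 7, and acid-assisted 1,6-addition of water at C7 rearomatises ring A and forms the C7–OH bond. The closest known reaction type is the dehydrogenative radical cross-coupling of monolignols with phenols to 8-O-4' quinone methides followed by their hydration, the bond-forming event of lignin biosynthesis. No ring is closed. C8 arises in an uncontrolled radical recombination and C7 by water attack on either face of the planar methide, so both are formed without control and are deliberately reset in steps 8 and 9. The step needs cross-coupling over 8–8 and 8–O–4 self-coupling of 3, and O4'–C8 regiochemistry. These are secured by the methoxy groups on C3/C5 and C3'/C5' and the alkyl group on C1', which leave O4' as the only productive site of ring B and C8 as the only productive carbon of the sinapyl radical; by the persistence of the ring B radical, which has no productive self-coupling mode; and by feeding 3 and oxidant slowly into an excess of 6.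

Step 5
Reactants: 8 syringylglycerol 8-O-4' dihydrosinapyl ether; 9 diethyl bromomalonate
Product: 10 diethyl aryloxymalonate of 8 at O4 of ring A
Conditions: 9 (1.1 equiv), K2CO3, acetone, rt to 45 °C
Reagents that add atoms: none
Why: Williamson ether synthesis in which carbonate deprotonates only the phenol (the three aliphatic hydroxyls stay neutral) and the doubly carbonyl-activated bromide is reactive enough for the di-ortho-substituted phenoxide; the new malonate carbon is not stereogenic.

Step 6
Reactants: 10 diethyl aryloxymalonate
Product: 11 pentaol with the constitution of the target (all four stereoisomers)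
Conditions: LiBH4 (6 equiv), THF–MeOH, 0 °C to rt
Reagents that add atoms: none
Why: Borohydride reduction of both α-aryloxy esters to primary alcohols; LiBH4 tolerates the free hydroxyls, the aryl ethers and the benzylic carbinol, and the carbon bearing two identical CH2OH arms is not a stereocenter.

Step 7
Reactants: 11 pentaol
Product: 12 tetrakis-TBS ether with free C7–OH
Conditions: TBSCl (4.4 equiv), imidazole, DMF, 0 °C
Reagents that add atoms: tert-butyldimethylsilyl chloride, CC(C)(C)[Si](C)(C)Cl
Why: Imidazole-promoted silyl ether formation, selective for the four primary hydroxyls because the secondary benzylic C7–OH is shielded by ring A and the aryloxy-bearing C8; no stereocenter is touched.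

Step 8
Reactants: 12 tetrakis-TBS ether
Product: 13 C7 ketone (racemic at C8)
Conditions: Dess–Martin periodinane, pyridine, CH2Cl2, 0 °C to rt
Reagents that add atoms: none
Why: Dess–Martin oxidation of the only free hydroxyl gives the aryl ketone, which merges the erythro and threo series into a single racemate and makes C8–H enolisable for step 9.

Step 9
Reactants: 13 C7 ketone
Product: 14 (7R,8R)-tetrakis-TBS alcohol
Conditions: RuCl[(S,S)-TsDPEN](p-cymene) (5 mol %), HCO2H–Et3N (1:1), DMF, 40 °C
Reagents that add atoms: none
Why: Proposed new method: the divalent ruthenium hydride generated from the precatalyst and formate delivers H−/H+ to the aryl ketone through the six-membered outer-sphere transition state of the Noyori–Ikariya asymmetric transfer hydrogenation, with the CH/π contact between p-cymene and ring A fixing the carbonyl face so that C7 should become R; Et3N meanwhile enolises C8–H (acidified by the ketone and the aryloxy oxygen) and interconverts the ketone enantiomers, and the Felkin–Anh-matched (8R) enantiomer (aryloxy group anti to the incoming hydride) should be reduced faster, so C8 should end up R and the threo (7R,8R) isomer should dominate. The closest known reaction type is the transfer hydrogenation with dynamic kinetic resolution of racemic benzoin to (R,R)-hydrobenzoin with this same catalyst, and of α-alkoxy β-keto esters to syn α-alkoxy β-hydroxy esters; here it is extended to an α-aryloxy β-silyloxy propiophenone that has no second carbonyl group.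

Step 10
Reactants: 14 (7R,8R)-tetrakis-TBS alcohol
Product: 15 CNP0186584.2
Conditions: HF·pyridine, pyridine–THF, 0 °C to rt; Me3SiOMe quench
Reagents that add atoms: none
Why: Fluoride-driven cleavage of the four primary Si–O bonds in a pyridine-buffered medium that should neither ionise the electron-rich benzylic C7 carbinol nor enolise any centre, so both stereocenters are kept.

**Compound list**

1 | sinapic acid, (E)-3-(4-hydroxy-3,5-dimethoxyphenyl)prop-2-enoic acid | COc1cc(/C=C/C(=O)O)cc(OC)c1O | starting material
2 | methyl sinapate, methyl (E)-3-(4-hydroxy-3,5-dimethoxyphenyl)prop-2-enoate | COC(=O)/C=C/c1cc(OC)c(O)c(OC)c1 | intermediate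
3 | sinapyl alcohol, 4-[(E)-3-hydroxyprop-1-enyl]-2,6-dimethoxyphenol | COc1cc(/C=C/CO)cc(OC)c1O | intermediate
4 | 4-allyl-2,6-dimethoxyphenol | COc1cc(CC=C)cc(OC)c1O | starting material
5 | bis-9-BBN adduct, 9-{3-[4-(9-borabicyclo[3.3.1]non-9-yloxy)-3,5-dimethoxyphenyl]propyl}-9-borabicyclo[3.3.1]nonane (not isolated) | COc1cc(CCCB2C3CCCC2CCC3)cc(OC)c1OB1C2CCCC1CCC2 | intermediate
6 | dihydrosinapyl alcohol, 4-(3-hydroxypropyl)-2,6-dimethoxyphenol | COc1cc(CCCO)cc(OC)c1O | intermediate
7 | quinone methide, 4-{3-hydroxy-2-[4-(3-hydroxypropyl)-2,6-dimethoxyphenoxy]propylidene}-2,6-dimethoxycyclohexa-2,5-dien-1-one, racemic at C8 (not isolated) | COC1=CC(=CC(CO)Oc2c(OC)cc(CCCO)cc2OC)C=C(OC)C1=O | intermediate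
8 | syringylglycerol 8-O-4' dihydrosinapyl ether, 1-(4-hydroxy-3,5-dimethoxyphenyl)-2-[4-(3-hydroxypropyl)-2,6-dimethoxyphenoxy]propane-1,3-diol, racemic erythro and threo | COc1cc(C(O)C(CO)Oc2c(OC)cc(CCCO)cc2OC)cc(OC)c1O | intermediate
9 | diethyl bromomalonate | CCOC(=O)C(Br)C(=O)OCC | starting material
10 | diethyl 2-{4-[1,3-dihydroxy-2-[4-(3-hydroxypropyl)-2,6-dimethoxyphenoxy]propyl]-2,6-dimethoxyphenoxy}malonate, racemic erythro and threo | CCOC(=O)C(Oc1c(OC)cc(C(O)C(CO)Oc2c(OC)cc(CCCO)cc2OC)cc1OC)C(=O)OCC | intermediate
11 | 1-[4-(1,3-dihydroxypropan-2-yloxy)-3,5-dimethoxyphenyl]-2-[4-(3-hydroxypropyl)-2,6-dimethoxyphenoxy]propane-1,3-diol, racemic erythro and threo | COc1cc(C(O)C(CO)Oc2c(OC)cc(CCCO)cc2OC)cc(OC)c1OC(CO)CO | intermediate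
12 | tetrakis-TBS ether of 11 (C9–O, C9'–O and both glyceryl oxygens silylated, C7–OH free), racemic erythro and threo | COc1cc(C(O)C(CO[Si](C)(C)C(C)(C)C)Oc2c(OC)cc(CCCO[Si](C)(C)C(C)(C)C)cc2OC)cc(OC)c1OC(CO[Si](C)(C)C(C)(C)C)CO[Si](C)(C)C(C)(C)C | intermediate
13 | C7 ketone of 12, racemic at C8 | COc1cc(C(=O)C(CO[Si](C)(C)C(C)(C)C)Oc2c(OC)cc(CCCO[Si](C)(C)C(C)(C)C)cc2OC)cc(OC)c1OC(CO[Si](C)(C)C(C)(C)C)CO[Si](C)(C)C(C)(C)C | intermediate
14 | (7R,8R)-tetrakis-TBS alcohol (threo) | COc1cc([C@@H](O)[C@@H](CO[Si](C)(C)C(C)(C)C)Oc2c(OC)cc(CCCO[Si](C)(C)C(C)(C)C)cc2OC)cc(OC)c1OC(CO[Si](C)(C)C(C)(C)C)CO[Si](C)(C)C(C)(C)C | intermediate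
15 | CNP0186584.2, (1R,2R)-1-[4-(1,3-dihydroxypropan-2-yloxy)-3,5-dimethoxyphenyl]-2-[4-(3-hydroxypropyl)-2,6-dimethoxyphenoxy]propane-1,3-diol | COc1cc([C@@H](O)[C@@H](CO)Oc2c(OC)cc(CCCO)cc2OC)cc(OC)c1OC(CO)CO | target

**Step count and risks**

Total step count: 10. Longest linear sequence: 9 steps (1, 2, 4, 5, 6, 7, 8, 9, 10, from sinapic acid).

Steps most likely to fail:

1. Step 9 (proposed new method). Enolisation at C8 may be slower than hydride transfer, so the reduction stops being dynamic and gives a mixture of diastereomers or leaves one ketone enantiomer behind. The enol(ate) may also expel the C9 silyloxy group. The fallback uses known chemistry and sets out from 13. Reduction with the bulky, non-chelating hydride LiBH(s-Bu)3 in THF at −78 °C should follow Felkin–Anh control and give, after removal of the minor erythro isomer on silica, the racemic threo tetrakis-TBS alcohol F1. Preparative HPLC of F1 on an amylose tris(3,5-dimethylphenylcarbamate) phase would separate the enantiomers, and the (7R,8R) enantiomer is 14, where the route resumes.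

2. Step 4 (key step). Self-coupling of sinapyl radicals and disproportionation of ring B phenoxy radicals may outrun the cross-coupling, and hydration of the syringyl quinone methide may be sluggish. The fallback builds the same arylglycerol ether by ionic chemistry and sets out from 6. O-alkylation of the phenol with ethyl bromoacetate (K2CO3, acetone) would give ethyl 2-[4-(3-hydroxypropyl)-2,6-dimethoxyphenoxy]acetate F2. Its lithium enolate (LiN(i-Pr)2, 2.2 equiv, THF, −78 °C, the side-chain hydroxyl carried as its lithium alkoxide) would add to commercial 4-(benzyloxy)-3,5-dimethoxybenzaldehyde in an aldol addition to give the β-hydroxy ester F3 as an erythro/threo mixture. LiAlH4 in THF would reduce the ester to the O4-benzyl ether of 8, F4. Hydrogenolysis (H2, Pd/C, EtOAc–EtOH) would free the ring A phenol and return to the route at 8.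

3. Step 7. Rate discrimination between the β-branched primary C9–OH and the secondary benzylic C7–OH may be insufficient, giving under- and over-silylated mixtures. The fallback reverses the order of protection and oxidation and sets out from 11. DDQ in 1,4-dioxane (rt to 50 °C) should oxidise only the electron-rich benzylic carbinol, by hydride abstraction, to give the keto tetraol F5. Exhaustive silylation of its four primary hydroxyls (TBSCl, imidazole, DMF) then needs no selectivity and returns to the route at 13.

**Further compounds**

F1 | step 9 | racemic threo tetrakis-TBS alcohol, (7R,8R) and (7S,8S) enantiomers | COc1cc([C@@H](O)[C@@H](CO[Si](C)(C)C(C)(C)C)Oc2c(OC)cc(CCCO[Si](C)(C)C(C)(C)C)cc2OC)cc(OC)c1OC(CO[Si](C)(C)C(C)(C)C)CO[Si](C)(C)C(C)(C)C.COc1cc([C@H](O)[C@H](CO[Si](C)(C)C(C)(C)C)Oc2c(OC)cc(CCCO[Si](C)(C)C(C)(C)C)cc2OC)cc(OC)c1OC(CO[Si](C)(C)C(C)(C)C)CO[Si](C)(C)C(C)(C)C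
F2 | step 4 | ethyl 2-[4-(3-hydroxypropyl)-2,6-dimethoxyphenoxy]acetate | CCOC(=O)COc1c(OC)cc(CCCO)cc1OC
F3 | step 4 | ethyl 3-[4-(benzyloxy)-3,5-dimethoxyphenyl]-3-hydroxy-2-[4-(3-hydroxypropyl)-2,6-dimethoxyphenoxy]propanoate, racemic erythro and threo | CCOC(=O)C(Oc1c(OC)cc(CCCO)cc1OC)C(O)c1cc(OC)c(OCc2ccccc2)c(OC)c1
F4 | step 4 | 1-[4-(benzyloxy)-3,5-dimethoxyphenyl]-2-[4-(3-hydroxypropyl)-2,6-dimethoxyphenoxy]propane-1,3-diol, racemic erythro and threo | COc1cc(C(O)C(CO)Oc2c(OC)cc(CCCO)cc2OC)cc(OC)c1OCc1ccccc1
F5 | step 7 | 1-[4-(1,3-dihydroxypropan-2-yloxy)-3,5-dimethoxyphenyl]-3-hydroxy-2-[4-(3-hydroxypropyl)-2,6-dimethoxyphenoxy]propan-1-one, racemic at C8 | COc1cc(C(=O)C(CO)Oc2c(OC)cc(CCCO)cc2OC)cc(OC)c1OC(CO)CO
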